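**Retrosynthetic overview**
1. Target ⇒ terminal alkyne on the quaternary carbon (Z-selective Ru-catalysed AcOH addition, last step) and a trans-2-ethynylcyclohexanol (Pd cyclocarbonylation to the α-methylene lactone; lactone ring formed second).
2. Cyclohexane (formed first) ⇒ open-chain aldehyde closed by a type-I carbonyl-ene (Prins-type) reaction onto an isobutenyl group (ring C–C bond, OH and isopropenyl).
3. Open chain ⇒ α-hydroxy aldehyde + racemic formyl-masked propargyl bromide (chelation-controlled indium propargylation; one C–C bond, two stereocentres).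
4. α-Hydroxy aldehyde ⇒ 2,3-epoxy alcohol by the key semipinacol 1,2-alkenyl shift (quaternary stereocentre plus adjacent carbinol); epoxide from Sharpless epoxidation.
5. Epoxy alcohol ⇒ C5 enal + isobutenyl Grignard; propargyl bromide ⇒ dimethoxyacetaldehyde + ethynyl Grignard.

Assumption: the O-acetyl group of commercial starting material 1 is counted as a protecting group (it is cleaved in step 1); locants in names follow each compound's own IUPAC numbering.

**Step 1**
Reactants: 1 (2E)-3-methyl-4-oxobut-2-en-1-yl acetate; 2 (2-methylprop-1-en-1-yl)magnesium bromide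
Product: 4 rac-(2E)-3,6-dimethylhepta-2,5-diene-1,4-diol, via Grignard adduct monoacetate 3 (not isolated)
Conditions: 2 (1.05 equiv), THF, −78 °C; then K2CO3 (cat.), MeOH, 0 °C to rt; H2O
Reagents that add atoms: none
Why: Chemoselective Grignard 1,2-addition to the aldehyde at −78 °C (the allylic acetate survives) followed by in-flask transesterification; the carbinol centre is racemic, which is harmless because it becomes the aldehyde carbon in step 3.

**Step 2**
Reactants: 4 rac-(2E)-3,6-dimethylhepta-2,5-diene-1,4-diol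
Product: 5 (1RS)-1-[(2S,3S)-3-(hydroxymethyl)-2-methyloxiran-2-yl]-3-methylbut-2-en-1-ol
Conditions: Ti(OiPr)4 (10 mol %), L-(+)-DIPT (12 mol %), t-BuOOH, 4 Å MS, CH2Cl2, −25 °C; non-basic work-up
Reagents that add atoms: tert-butyl hydroperoxide, CC(C)(C)OO
Why: Sharpless asymmetric epoxidation directed by the primary allylic alcohol of a geraniol-type alkene, so L-(+)-tartrate gives the (2S,3S)-oxirane from both carbinol epimers, while the Z-substituted isobutenyl alkene is too slow to compete.

**Step 3**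
Reactants: 5 (1RS)-1-[(2S,3S)-3-(hydroxymethyl)-2-methyloxiran-2-yl]-3-methylbut-2-en-1-ol
Product: 7 (3S,4R)-3-methyl-3-(2-methylprop-1-en-1-yl)oxolane-2,4-diol (lactol), via open-chain hydroxy aldehyde 6 (not isolated)
Conditions: BF3·OEt2 (20 mol %), CH2Cl2, −78 to −40 °C
Reagents that add atoms: none
Why: Semipinacol (Suzuki–Tsuchihashi-type) rearrangement of a 2,3-epoxy alcohol: the oxirane opens at its tertiary carbon while the isobutenyl group shifts 1,2 from the carbinol carbon anti to the departing oxygen, which sets the quaternary C(Me)(CHO)(alkenyl) centre with inversion and keeps the neighbouring secondary C–O centre, and both carbinol epimers converge on one product that closes to the lactol.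

**Step 4**
Reactants: 7 (3S,4R)-3-methyl-3-(2-methylprop-1-en-1-yl)oxolane-2,4-diol
Product: 8 (2R,3R)-3-ethynyl-3,5-dimethylhex-4-ene-1,2-diol
Conditions: dimethyl (1-diazo-2-oxopropyl)phosphonate, K2CO3, MeOH, 0 °C to rt
Reagents that add atoms: Ohira–Bestmann reagent, CC(=O)C(=[N+]=[N-])P(=O)(OC)OC
Why: Ohira–Bestmann (Seyferth–Gilbert) homologation of the lactol-masked, non-enolisable aldehyde to the terminal alkyne without touching a stereocentre.

**Step 5**
Reactants: 8 (2R,3R)-3-ethynyl-3,5-dimethylhex-4-ene-1,2-diol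
Product: 9 (2R,3R)-3-ethynyl-2-hydroxy-3,5-dimethylhex-4-enal
Conditions: TEMPO (10 mol %), NCS, Bu4NCl (cat.), CH2Cl2/aq. NaHCO3–K2CO3 (pH 8.6), 0 °C; used crude at once
Reagents that add atoms: none
Why: Oxoammonium (TEMPO/NCS) oxidation is selective for the primary alcohol over the neopentyl secondary one and stops at the aldehyde.

**Step 6**
Reactants: 10 2,2-dimethoxyacetaldehyde; 11 ethynylmagnesium bromide
Product: 12 rac-1,1-dimethoxybut-3-yn-2-ol
Conditions: THF, −78 to 0 °C; H2O
Reagents that add atoms: none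
Why: Grignard 1,2-addition of the acetylide to the aldehyde; the racemate is what step 8 needs.

**Step 7**
Reactants: 12 rac-1,1-dimethoxybut-3-yn-2-ol
Product: 13 rac-3-bromo-4,4-dimethoxybut-1-yne
Conditions: CBr4, PPh3, CH2Cl2, 0 °C
Reagents that add atoms: carbon tetrabromide, BrC(Br)(Br)Br
Why: Appel bromination of the propargylic alcohol; any SN2′ bromoallene isomer gives the same organoindium species in step 8.

**Step 8**
Reactants: 9 (2R,3R)-3-ethynyl-2-hydroxy-3,5-dimethylhex-4-enal; 13 rac-3-bromo-4,4-dimethoxybut-1-yne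
Product: 14 (3R,4R,5R,6R)-3-(dimethoxymethyl)-6-ethynyl-6,8-dimethylnon-7-en-1-yne-4,5-diol
Conditions: 13 (2.5 equiv), In powder, DMF–THF, rt, 1 h; then 9, −20 °C to rt; pH 7 buffer
Reagents that add atoms: none
Why: Proposed new method: a stereoconvergent, chelation-controlled indium Barbier propargylation in which the racemic bromide gives a configurationally labile allenylindium (its axial enantiomers interconvert by In-to-In SE2′ exchange and propargyl–allenyl metallotropy) and the α-hydroxy aldehyde, held as a five-membered indium chelate whose quaternary substituent blocks one face, reacts through a six-membered cyclic SE2′ transition state with the matched allenyl enantiomer, giving the anti C3/C4 and syn C4/C5 relationships; the closest known reactions are anti-selective additions of pre-formed enantioenriched allenylindium reagents to aldehydes and chelation-controlled indium allylation of α-hydroxy aldehydes.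

**Step 9**
Reactants: 14 (3R,4R,5R,6R)-3-(dimethoxymethyl)-6-ethynyl-6,8-dimethylnon-7-en-1-yne-4,5-diol; 15 angelic acid, (2Z)-2-methylbut-2-enoic acid
Product: 16 (3R,4R,5R,6R)-3-(dimethoxymethyl)-6-ethynyl-5-hydroxy-6,8-dimethylnon-7-en-1-yn-4-yl (2Z)-2-methylbut-2-enoate
Conditions: 15, 2,4,6-trichlorobenzoyl chloride, Et3N, toluene, rt; then 14, 75 °C (no DMAP)
Reagents that add atoms: none
Why: Yamaguchi mixed-anhydride esterification without DMAP keeps the Z (angelate) geometry and acylates the C4 hydroxyl in preference to the neopentyl C5 hydroxyl next to the quaternary carbon.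

**Step 10**
Reactants: 16 mono-angelate from step 9
Product: 17 (3R,4R,5R,6R)-5-acetoxy-3-(dimethoxymethyl)-6-ethynyl-6,8-dimethylnon-7-en-1-yn-4-yl (2Z)-2-methylbut-2-enoate
Conditions: Ac2O, DMAP (cat.), pyridine, CH2Cl2, rt
Reagents that add atoms: acetic anhydride, CC(=O)OC(C)=O
Why: DMAP-catalysed acetylation of the remaining hindered secondary alcohol.

**Step 11**
Reactants: 17 diester acetal from step 10
Product: 18 (3R,4R,5R,6R)-5-acetoxy-6-ethynyl-3-formyl-6,8-dimethylnon-7-en-1-yn-4-yl (2Z)-2-methylbut-2-enoate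
Conditions: LiBF4, MeCN–H2O (50:1), 0 °C to rt; used crude at once
Reagents that add atoms: water, O
Why: Mild Lewis acid-promoted hydrolysis of the dimethyl acetal leaves both esters intact, and the base-free medium avoids β-elimination or epimerisation of the α-branched aldehyde.

**Step 12**
Reactants: 18 aldehyde from step 11
Product: 19 (1R,2R,3R,4S,5R,6S)-2-acetoxy-3,6-diethynyl-5-hydroxy-3-methyl-4-(prop-1-en-2-yl)cyclohexyl (2Z)-2-methylbut-2-enoate
Conditions: Me2AlCl (2.5 equiv), CH2Cl2, −78 to −30 °C; Rochelle salt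
Reagents that add atoms: none
Why: Type-I intramolecular carbonyl-ene (Prins-type) cyclisation of the citronellal-to-isopulegol kind: in the chair transition state the three existing ring substituents sit equatorial, so the new hydroxyl and isopropenyl groups form equatorial and trans, which sets both new stereocentres.

**Step 13**
Reactants: 19 cyclohexanol from step 12
Product: 20 (3aS,4R,5R,6R,7S,7aR)-5-acetoxy-6-ethynyl-6-methyl-3-methylidene-2-oxo-7-(prop-1-en-2-yl)octahydro-1-benzofuran-4-yl (2Z)-2-methylbut-2-enoate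
Conditions: PdCl2 (5 mol %), PPh3, SnCl2 (5 mol %), CO (7 atm), MeCN, 75 °C
Reagents that add atoms: carbon monoxide, [C-]#[O+]
Why: Pd-catalysed cyclocarbonylation of a homopropargylic alcohol (alkoxycarbonyl-palladium adds syn across the neighbouring alkyne) gives the trans-fused α-methylene-γ-butyrolactone; the second alkyne has no free hydroxyl nearby and stays.

**Step 14**
Reactants: 20 alkynyl lactone from step 13
Product: 21 (3aS,4R,5R,6S,7S,7aR)-5-acetoxy-6-[(Z)-2-acetoxyethenyl]-6-methyl-3-methylidene-2-oxo-7-(prop-1-en-2-yl)octahydro-1-benzofuran-4-yl (2Z)-2-methylbut-2-enoate (CNP0582479.1)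
Conditions: Ru(methallyl)2(dppb) (5 mol %), AcOH (2 equiv), toluene, 65 °C
Reagents that add atoms: acetic acid, CC(=O)O
Why: Ru-vinylidene-mediated anti-Markovnikov hydro-oxycarbonylation of the terminal alkyne, in which acetate attacks the vinylidene α-carbon and gives the Z-enol acetate.

**Compound list**
1 | (2E)-3-methyl-4-oxobut-2-en-1-yl acetate | CC(=O)OC/C=C(\C)C=O | starting material
2 | (2-methylprop-1-en-1-yl)magnesium bromide | CC(C)=C[Mg]Br | starting material
3 | rac-(2E)-4-hydroxy-3,6-dimethylhepta-2,5-dien-1-yl acetate (present as its magnesium alkoxide) | CC(=O)OC/C=C(\C)C(O)C=C(C)C | intermediate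
4 | rac-(2E)-3,6-dimethylhepta-2,5-diene-1,4-diol | OC/C=C(\C)C(O)C=C(C)C | intermediate
5 | (1RS)-1-[(2S,3S)-3-(hydroxymethyl)-2-methyloxiran-2-yl]-3-methylbut-2-en-1-ol | OC[C@@H]1O[C@@]1(C)C(O)C=C(C)C | intermediate
6 | (2S,3R)-3,4-dihydroxy-2-methyl-2-(2-methylprop-1-en-1-yl)butanal | OC[C@H](O)[C@@](C)(C=O)C=C(C)C | intermediate
7 | (3S,4R)-3-methyl-3-(2-methylprop-1-en-1-yl)oxolane-2,4-diol (lactol, both anomers) | OC1OC[C@H](O)[C@]1(C)C=C(C)C | intermediate
8 | (2R,3R)-3-ethynyl-3,5-dimethylhex-4-ene-1,2-diol | OC[C@H](O)[C@@](C)(C#C)C=C(C)C | intermediate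
9 | (2R,3R)-3-ethynyl-2-hydroxy-3,5-dimethylhex-4-enal | O=C[C@H](O)[C@@](C)(C#C)C=C(C)C | intermediate
10 | 2,2-dimethoxyacetaldehyde | COC(OC)C=O | starting material
11 | ethynylmagnesium bromide | C#C[Mg]Br | starting material
12 | rac-1,1-dimethoxybut-3-yn-2-ol | COC(OC)C(O)C#C | intermediate
13 | rac-3-bromo-4,4-dimethoxybut-1-yne | COC(OC)C(Br)C#C | intermediate
14 | (3R,4R,5R,6R)-3-(dimethoxymethyl)-6-ethynyl-6,8-dimethylnon-7-en-1-yne-4,5-diol | COC(OC)[C@H](C#C)[C@@H](O)[C@H](O)[C@@](C)(C#C)C=C(C)C | intermediate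
15 | angelic acid, (2Z)-2-methylbut-2-enoic acid | C/C=C(/C)C(=O)O | starting material
16 | (3R,4R,5R,6R)-3-(dimethoxymethyl)-6-ethynyl-5-hydroxy-6,8-dimethylnon-7-en-1-yn-4-yl (2Z)-2-methylbut-2-enoate | COC(OC)[C@H](C#C)[C@@H](OC(=O)/C(C)=C\C)[C@H](O)[C@@](C)(C#C)C=C(C)C | intermediate
17 | (3R,4R,5R,6R)-5-acetoxy-3-(dimethoxymethyl)-6-ethynyl-6,8-dimethylnon-7-en-1-yn-4-yl (2Z)-2-methylbut-2-enoate | COC(OC)[C@H](C#C)[C@@H](OC(=O)/C(C)=C\C)[C@H](OC(C)=O)[C@@](C)(C#C)C=C(C)C | intermediate
18 | (3R,4R,5R,6R)-5-acetoxy-6-ethynyl-3-formyl-6,8-dimethylnon-7-en-1-yn-4-yl (2Z)-2-methylbut-2-enoate | O=C[C@H](C#C)[C@@H](OC(=O)/C(C)=C\C)[C@H](OC(C)=O)[C@@](C)(C#C)C=C(C)C | intermediate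
19 | (1R,2R,3R,4S,5R,6S)-2-acetoxy-3,6-diethynyl-5-hydroxy-3-methyl-4-(prop-1-en-2-yl)cyclohexyl (2Z)-2-methylbut-2-enoate | O[C@H]1[C@H](C#C)[C@@H](OC(=O)/C(C)=C\C)[C@H](OC(C)=O)[C@@](C)(C#C)[C@@H]1C(=C)C | intermediate
20 | (3aS,4R,5R,6R,7S,7aR)-5-acetoxy-6-ethynyl-6-methyl-3-methylidene-2-oxo-7-(prop-1-en-2-yl)octahydro-1-benzofuran-4-yl (2Z)-2-methylbut-2-enoate | C=C1C(=O)O[C@H]2[C@H]1[C@@H](OC(=O)/C(C)=C\C)[C@H](OC(C)=O)[C@@](C)(C#C)[C@@H]2C(=C)C | intermediate
21 | (3aS,4R,5R,6S,7S,7aR)-5-acetoxy-6-[(Z)-2-acetoxyethenyl]-6-methyl-3-methylidene-2-oxo-7-(prop-1-en-2-yl)octahydro-1-benzofuran-4-yl (2Z)-2-methylbut-2-enoate | C=C1C(=O)O[C@H]2[C@H]1[C@@H](OC(=O)/C(C)=C\C)[C@H](OC(C)=O)[C@@](C)(/C=C\OC(C)=O)[C@@H]2C(=C)C | target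

**Step count and risks**
Total steps: 14. Longest linear sequence: 12 (steps 1–5 and 8–14).

Most likely to fail, in this order: step 8, step 9, step 3.

Step 8 (proposed new method): the allenylindium may not racemise fast enough, or chelation may not override the reagent's own preference, which would give diastereomer mixtures. The fallback sets out from 12 (with 9) and comes back at 14, and uses reagent control with a pre-formed enantioenriched allenylindium. Lipase-catalysed acylation of 12 (vinyl acetate; Kazlauskas rule) gives (R)-1,1-dimethoxybut-3-yn-2-yl acetate F4. Methanolysis (K2CO3, MeOH) gives (R)-1,1-dimethoxybut-3-yn-2-ol F5. Mesylation (MsCl, Et3N) gives (R)-1,1-dimethoxybut-3-yn-2-yl methanesulfonate F6. F6 is then coupled with 9 by Pd(0)-catalysed oxidative transmetalation with InI (Pd(dppf)Cl2, THF–HMPA); the anti-SN2′/syn-SE2′ course means net inversion at the propargylic carbon and delivers 14.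

Step 9: the two secondary hydroxyls may not be differentiated well enough, or the acyl group may migrate. The fallback sets out from 8 and comes back at 16, and fixes the regiochemistry with a protecting group that also chelates. Diol 8 and 4-methoxybenzaldehyde dimethyl acetal (CSA) give the 4-methoxybenzylidene acetal of diol 8 F7. DIBAL opens it to (2R,3R)-3-ethynyl-2-[(4-methoxyphenyl)methoxy]-3,5-dimethylhex-4-en-1-ol F8. Dess–Martin oxidation gives (2R,3R)-3-ethynyl-2-[(4-methoxyphenyl)methoxy]-3,5-dimethylhex-4-enal F9. Chelation- and reagent-controlled propargylation with F6 (Pd(dppf)Cl2, InI) gives (3R,4R,5R,6R)-3-(dimethoxymethyl)-6-ethynyl-5-[(4-methoxyphenyl)methoxy]-6,8-dimethylnon-7-en-1-yn-4-ol F10. Yamaguchi angeloylation with 15 gives the 4-O-angelate of that PMB ether F11, and DDQ (wet CH2Cl2) releases 16.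

Step 3: on the unprotected epoxy diol a 1,2-hydride shift, Payne-type equilibration, or different behaviour of the two carbinol epimers could compete. The fallback sets out from 5 and comes back at 8, and uses the silyl-assisted version of the rearrangement. TESCl/imidazole converts 5 into the bis(triethylsilyl) ether of epoxy diol 5 F1. Methylaluminium bis(4-bromo-2,6-di-tert-butylphenoxide) (CH2Cl2, −78 °C) triggers the epoxy silyl ether rearrangement with 1,4-silyl transfer to (2S,3R)-2-methyl-2-(2-methylprop-1-en-1-yl)-3,4-bis(triethylsilyloxy)butanal F2. Ohira–Bestmann homologation gives (2R,3R)-3-ethynyl-3,5-dimethyl-1,2-bis(triethylsilyloxy)hex-4-ene F3, and TBAF returns 8.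

**Further compounds**
F1 | step 3 | bis(triethylsilyl) ether of epoxy diol 5 | CC[Si](CC)(CC)OC[C@@H]1O[C@@]1(C)C(O[Si](CC)(CC)CC)C=C(C)C
F2 | step 3 | (2S,3R)-2-methyl-2-(2-methylprop-1-en-1-yl)-3,4-bis(triethylsilyloxy)butanal | CC[Si](CC)(CC)OC[C@H](O[Si](CC)(CC)CC)[C@@](C)(C=O)C=C(C)C
F3 | step 3 | (2R,3R)-3-ethynyl-3,5-dimethyl-1,2-bis(triethylsilyloxy)hex-4-ene | CC[Si](CC)(CC)OC[C@H](O[Si](CC)(CC)CC)[C@@](C)(C#C)C=C(C)C
F4 | step 8 | (R)-1,1-dimethoxybut-3-yn-2-yl acetate | COC(OC)[C@@H](C#C)OC(C)=O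
F5 | step 8 | (R)-1,1-dimethoxybut-3-yn-2-ol | COC(OC)[C@@H](C#C)O
F6 | step 8 | (R)-1,1-dimethoxybut-3-yn-2-yl methanesulfonate | COC(OC)[C@@H](C#C)OS(C)(=O)=O
F7 | step 9 | 4-methoxybenzylidene acetal of diol 8 (acetal carbon as a mixture) | COc1ccc(cc1)C1OC[C@H](O1)[C@@](C)(C#C)C=C(C)C
F8 | step 9 | (2R,3R)-3-ethynyl-2-[(4-methoxyphenyl)methoxy]-3,5-dimethylhex-4-en-1-ol | OC[C@H](OCc1ccc(OC)cc1)[C@@](C)(C#C)C=C(C)C
F9 | step 9 | (2R,3R)-3-ethynyl-2-[(4-methoxyphenyl)methoxy]-3,5-dimethylhex-4-enal | O=C[C@H](OCc1ccc(OC)cc1)[C@@](C)(C#C)C=C(C)C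
F10 | step 9 | (3R,4R,5R,6R)-3-(dimethoxymethyl)-6-ethynyl-5-[(4-methoxyphenyl)methoxy]-6,8-dimethylnon-7-en-1-yn-4-ol | COC(OC)[C@H](C#C)[C@@H](O)[C@H](OCc1ccc(OC)cc1)[C@@](C)(C#C)C=C(C)C
F11 | step 9 | (3R,4R,5R,6R)-3-(dimethoxymethyl)-6-ethynyl-5-[(4-methoxyphenyl)methoxy]-6,8-dimethylnon-7-en-1-yn-4-yl (2Z)-2-methylbut-2-enoate | COC(OC)[C@H](C#C)[C@@H](OC(=O)/C(C)=C\C)[C@H](OCc1ccc(OC)cc1)[C@@](C)(C#C)C=C(C)C
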